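## Retrosynthetic overview

1. The furan ring is opened to a terminal alkyne and 2,4-dihydroxy-5-iodoacetophenone (Sonogashira coupling, then 5-endo-dig closure). The tertiary alcohol travels as its triethylsilyl ether.
2. The alkyne comes from an α-methyl aldehyde by one-carbon homologation. Its CH(CH3) centre is set by Evans methylation of a 4-aryl-4-silyloxypentanoyl oxazolidinone.
3. The pentanoic acid comes from a homoallylic tertiary alcohol (hydroboration, oxidation). The key C–C bond (carbinol C–CH2) is made by catalytic asymmetric allylboration of 6-acetyl-7-methoxy-2,2-dimethyl-2H-chromene with diisopropyl allylboronate, which sets the tertiary carbinol.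
4. The methyl ketone comes from the 6-bromochromene (Br/Li exchange, Weinreb amide). The bromochromene comes from resorcinol and 3-methylbut-2-enoic acid via the chroman-4-one.
5. Ring order: the pyranone ring is built on the resorcinol ring first (step 1) and converted to the 2H-pyran in step 5; the furan ring is built on the second benzene ring last (step 18).

Assumption: the (S)-enantiomer of the dibromobinaphthol catalyst is taken to send the allyl group to the Si face of the methyl ketone, by analogy with acetophenone-type ketones; the configuration is confirmed on the first oxazolidinone imide against the known auxiliary centre, and the equally available (R)-catalyst is used if the sense proves opposite.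

Handling note: from the homoallylic alcohol onwards, all work-ups are kept at pH 7 or above and silica gel is pre-treated with 1% Et3N, because the dialkoxy-substituted tertiary benzylic C–O bond ionises easily in acid.

## Route

Step 1
Reactants: 1 resorcinol; 2 3-methylbut-2-enoic acid
Product: 4 7-hydroxy-2,2-dimethylchroman-4-one, via dihydroxyphenyl enone 3 (not isolated)
Conditions: P2O5/MeSO3H (1:10 w/w), 70 °C, 2 h; ice-water
Reagents that add atoms: none
Why: Friedel–Crafts acylation at C-4 of resorcinol (para to one OH, ortho to the other) gives enone 3, whose ortho phenol closes the pyranone ring by intramolecular oxa-Michael addition, so only the 7-hydroxy isomer can form.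

Step 2
Reactants: 4 7-hydroxy-2,2-dimethylchroman-4-one
Product: 5 7-methoxy-2,2-dimethylchroman-4-one
Conditions: MeI, K2CO3, acetone, reflux, 6 h
Reagents that add atoms: iodomethane, `CI`
Why: Williamson ether synthesis, in which the only acidic OH (the phenol para to the carbonyl) is deprotonated and methylated by an SN2 reaction.

Step 3
Reactants: 5 7-methoxy-2,2-dimethylchroman-4-one
Product: 6 6-bromo-7-methoxy-2,2-dimethylchroman-4-one
Conditions: N-bromosuccinimide (1.02 equiv), MeCN, 0 °C to rt, dark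
Reagents that add atoms: N-bromosuccinimide, `O=C1CCC(=O)N1Br`
Why: Electrophilic aromatic bromination goes to C-6, which is ortho to OMe, para to the ring oxygen, meta to the carbonyl and much less crowded than C-8, while polar MeCN without initiator or acid keeps the reagent off the C-3 methylene.

Step 4
Reactants: 6 6-bromo-7-methoxy-2,2-dimethylchroman-4-one
Product: 7 (±)-6-bromo-7-methoxy-2,2-dimethylchroman-4-ol
Conditions: NaBH4, MeOH/THF 1:1, 0 °C to rt
Reagents that add atoms: none
Why: Borohydride 1,2-reduction of the aryl ketone leaves the aryl bromide alone, and the new carbinol centre is racemic, which does not matter because step 5 erases it.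

Step 5
Reactants: 7 (±)-6-bromo-7-methoxy-2,2-dimethylchroman-4-ol
Product: 8 6-bromo-7-methoxy-2,2-dimethyl-2H-chromene
Conditions: p-toluenesulfonic acid monohydrate (2 mol %), toluene, reflux (Dean–Stark), 1 h
Reagents that add atoms: none
Why: Acid-catalysed E1 dehydration, in which the benzylic cation para to OMe forms easily and loses a C-3 proton to give the conjugated chromene, with low acid loading and azeotropic water removal to prevent dimerisation.

Step 6
Reactants: 8 6-bromo-7-methoxy-2,2-dimethyl-2H-chromene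
Product: 11 1-(7-methoxy-2,2-dimethyl-2H-chromen-6-yl)ethanone, via aryllithium 9 (not isolated), via lithium hemiaminal adduct 10 (not isolated)
Conditions: n-BuLi, THF, −78 °C, 30 min; MeC(O)N(OMe)Me, −78 to 0 °C; aq NH4Cl
Reagents that add atoms: n-butyllithium, `[Li]CCCC` (lithium stays only in 9 and 10); N-methoxy-N-methylacetamide, `CC(=O)N(C)OC`
Why: Bromine–lithium exchange followed by Weinreb ketone synthesis, in which aryllithium 9 adds only once because chelated adduct 10 survives until the quench.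

Step 7
Reactants: 12 allylmagnesium bromide; 13 triisopropyl borate
Product: 15 diisopropyl allylboronate (allyldiisopropoxyborane), via magnesium allylborate 14 (not isolated)
Conditions: Et2O, −78 °C to rt; HCl (2 M in Et2O, 1.0 equiv), 0 °C; filtration under Ar, distillation
Reagents that add atoms: none
Why: Grignard addition to the borate ester gives ate complex 14, and one equivalent of dry HCl removes one isopropoxide to leave the distillable, exchange-labile acyclic allylboronate that step 8 needs.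

Step 8 (key C–C bond)
Reactants: 11 1-(7-methoxy-2,2-dimethyl-2H-chromen-6-yl)ethanone; 15 diisopropyl allylboronate
Product: 17 (2S)-2-(7-methoxy-2,2-dimethyl-2H-chromen-6-yl)pent-4-en-2-ol, via tertiary alkyl borate 16 (not isolated)
Conditions: 15 (1.5 equiv), (S)-3,3'-dibromo-1,1'-bi-2-naphthol (15 mol %), PhCF3/toluene 3:1, −35 °C, 24–48 h; pH 7 phosphate buffer
Reagents that add atoms: none
Why: In this chiral-diol-catalysed asymmetric allylboration (carbonyl allylation), exchange of one isopropoxy group of 15 for the binaphthol gives a more Lewis-acidic chiral boronate that adds through a closed chair transition state (aryl equatorial, methyl axial) to the Si face of the ketone, setting the (S) tertiary carbinol under neutral conditions that the acid-labile product survives.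

Step 9
Reactants: 17 (2S)-2-(7-methoxy-2,2-dimethyl-2H-chromen-6-yl)pent-4-en-2-ol
Product: 18 triethyl{[(2S)-2-(7-methoxy-2,2-dimethyl-2H-chromen-6-yl)pent-4-en-2-yl]oxy}silane
Conditions: Et3SiOTf, 2,6-lutidine, CH2Cl2, −78 to −20 °C; aq NaHCO3
Reagents that add atoms: triethylsilyl trifluoromethanesulfonate, `CC[Si](CC)(CC)OS(=O)(=O)C(F)(F)F`
Why: Silyl ether protection with a silyl triflate and a hindered pyridine base silylates even tertiary alcohols at low temperature, and the excess base keeps the medium acid-free so that the benzylic C–O bond and its configuration are kept.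

Step 10
Reactants: 18 triethyl{[(2S)-2-(7-methoxy-2,2-dimethyl-2H-chromen-6-yl)pent-4-en-2-yl]oxy}silane
Product: 20 (4S)-4-(7-methoxy-2,2-dimethyl-2H-chromen-6-yl)-4-(triethylsilyloxy)pentan-1-ol, via B-alkyl-9-BBN adduct 19 (not isolated)
Conditions: 9-borabicyclo[3.3.1]nonane (9-BBN-H, 1.3 equiv), THF, 0 °C to rt; then 3 M NaOH, 30% H2O2, 0 °C
Reagents that add atoms: 9-BBN-H, `[H]B1C2CCCC1CCC2` (boron stays only in 19); hydrogen peroxide, `OO`
Why: In this Brown hydroboration–oxidation, bulky 9-BBN-H adds anti-Markovnikov to the monosubstituted alkene far faster than to the cis-disubstituted chromene alkene next to a quaternary carbon, and alkaline peroxide then replaces boron by OH without touching the silyl ether.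

Step 11
Reactants: 20 (4S)-4-(7-methoxy-2,2-dimethyl-2H-chromen-6-yl)-4-(triethylsilyloxy)pentan-1-ol
Product: 22 (4S)-4-(7-methoxy-2,2-dimethyl-2H-chromen-6-yl)-4-(triethylsilyloxy)pentanoic acid, via silyloxy aldehyde 21 (not isolated)
Conditions: nPr4N[RuO4] (10 mol %), N-methylmorpholine N-oxide monohydrate (10 equiv), MeCN, rt
Reagents that add atoms: water (from the N-oxide monohydrate), `O`
Why: Ley–Griffith perruthenate oxidation run with water present takes the alcohol to aldehyde 21, whose hydrate is oxidised on to the acid in a non-acidic medium that spares the silyl ether, the chromene alkene and the electron-rich arene.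

Step 12
Reactants: 22 (4S)-4-(7-methoxy-2,2-dimethyl-2H-chromen-6-yl)-4-(triethylsilyloxy)pentanoic acid; 23 (4S)-4-benzyl-1,3-oxazolidin-2-one
Product: 25 (4S)-4-benzyl-3-[(4S)-4-(7-methoxy-2,2-dimethyl-2H-chromen-6-yl)-4-(triethylsilyloxy)pentanoyl]-1,3-oxazolidin-2-one, via mixed pivalic anhydride 24 (not isolated)
Conditions: Me3CCOCl, Et3N, THF, −20 °C, 1 h; then LiCl, 23, −20 °C to rt
Reagents that add atoms: pivaloyl chloride, `CC(C)(C)C(=O)Cl` (stays only in 24)
Why: In this N-acylation of the Evans auxiliary through mixed anhydride 24, the bulky pivaloyl side steers the LiCl-activated oxazolidinone to the wanted carbonyl, and any (4R) material left by imperfect ee in step 8 becomes a diastereomer that chromatography or crystallisation removes.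

Step 13
Reactants: 25 (4S)-4-benzyl-3-[(4S)-4-(7-methoxy-2,2-dimethyl-2H-chromen-6-yl)-4-(triethylsilyloxy)pentanoyl]-1,3-oxazolidin-2-one
Product: 27 (4S)-4-benzyl-3-[(2S,4S)-4-(7-methoxy-2,2-dimethyl-2H-chromen-6-yl)-2-methyl-4-(triethylsilyloxy)pentanoyl]-1,3-oxazolidin-2-one, via sodium Z-enolate 26 (not isolated)
Conditions: NaN(SiMe3)2, THF, −78 °C, 45 min; MeI (5 equiv), −78 to −40 °C; pH 7 buffer
Reagents that add atoms: sodium bis(trimethylsilyl)amide, `C[Si](C)(C)[N-][Si](C)(C)C.[Na+]` (sodium stays only in 26); iodomethane, `CI`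
Why: In this Evans asymmetric alkylation, the chelated Z-enolate 26 is shielded on one face by the benzyl group of the (4S)-auxiliary, so MeI attacks the other face and sets the (2S) methyl-bearing centre (typically above 10:1, minor epimer removed by chromatography) without influence from the remote C-4 centre.

Step 14
Reactants: 27 (4S)-4-benzyl-3-[(2S,4S)-4-(7-methoxy-2,2-dimethyl-2H-chromen-6-yl)-2-methyl-4-(triethylsilyloxy)pentanoyl]-1,3-oxazolidin-2-one
Product: 28 (2S,4S)-4-(7-methoxy-2,2-dimethyl-2H-chromen-6-yl)-2-methyl-4-(triethylsilyloxy)pentan-1-ol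
Conditions: LiBH4, MeOH (2 equiv), Et2O, 0 °C; 1 M NaOH
Reagents that add atoms: none
Why: Reductive removal of the auxiliary with methanol-activated LiBH4 reduces the exocyclic imide carbonyl to the primary alcohol without enolisation, so C-2 is not epimerised and 23 is recovered.

Step 15
Reactants: 28 (2S,4S)-4-(7-methoxy-2,2-dimethyl-2H-chromen-6-yl)-2-methyl-4-(triethylsilyloxy)pentan-1-ol
Product: 29 (2S,4S)-4-(7-methoxy-2,2-dimethyl-2H-chromen-6-yl)-2-methyl-4-(triethylsilyloxy)pentanal
Conditions: nPr4N[RuO4] (5 mol %), N-methylmorpholine N-oxide (1.5 equiv), 4 Å molecular sieves, CH2Cl2, rt, 30 min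
Reagents that add atoms: none
Why: Ley–Griffith oxidation under neutral, anhydrous conditions stops at the aldehyde and neither epimerises the α-centre nor harms the alkene, arene or silyl ether.

Step 16
Reactants: 29 (2S,4S)-4-(7-methoxy-2,2-dimethyl-2H-chromen-6-yl)-2-methyl-4-(triethylsilyloxy)pentanal
Product: 30 triethyl{[(2S,4S)-2-(7-methoxy-2,2-dimethyl-2H-chromen-6-yl)-4-methylhex-5-yn-2-yl]oxy}silane
Conditions: MeC(O)C(N2)P(O)(OMe)2 (1.5 equiv), K2CO3 (2 equiv), MeOH, 0 °C to rt
Reagents that add atoms: dimethyl (1-diazo-2-oxopropyl)phosphonate, `COP(=O)(OC)C(=[N+]=[N-])C(C)=O`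
Why: Seyferth–Gilbert homologation in the Ohira–Bestmann version turns the aldehyde into the terminal alkyne with one added carbon under mild carbonate/methanol conditions at which α-methyl aldehydes keep their configuration.

Step 17
Reactants: 31 2,4-dihydroxyacetophenone
Product: 32 2,4-dihydroxy-5-iodoacetophenone
Conditions: ICl (1.0 equiv), AcOH, rt; recrystallisation
Reagents that add atoms: iodine monochloride, `ClI`
Why: Electrophilic aromatic iodination in acidic medium goes to C-5 (para to the chelated 2-OH, ortho to the 4-OH) rather than to crowded C-3, and one equivalent of reagent plus recrystallisation removes traces of 3-iodo and diiodo products.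

Step 18
Reactants: 30 triethyl{[(2S,4S)-2-(7-methoxy-2,2-dimethyl-2H-chromen-6-yl)-4-methylhex-5-yn-2-yl]oxy}silane; 32 2,4-dihydroxy-5-iodoacetophenone
Product: 34 1-{6-hydroxy-2-[(2S,4S)-4-(7-methoxy-2,2-dimethyl-2H-chromen-6-yl)-4-(triethylsilyloxy)pentan-2-yl]-1-benzofuran-5-yl}ethanone, via ortho-alkynylphenol 33 (not isolated)
Conditions: PdCl2(PPh3)2 (4 mol %), CuI (8 mol %), Et3N (4 equiv), DMF, Ar, rt 2 h then 70 °C, 12 h
Reagents that add atoms: none
Why: Sonogashira coupling (oxidative addition of the aryl iodide to zerovalent palladium, transfer of the copper acetylide) gives 33, whose 4-OH next to the triple bond closes the furan ring in the same pot by 5-endo-dig heteroannulation, while the acetyl-chelated 2-OH cannot reach the alkyne and no stereocentre is touched.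

Step 19
Reactants: 34 1-{6-hydroxy-2-[(2S,4S)-4-(7-methoxy-2,2-dimethyl-2H-chromen-6-yl)-4-(triethylsilyloxy)pentan-2-yl]-1-benzofuran-5-yl}ethanone
Product: 35 1-{6-hydroxy-2-[(2S,4S)-4-hydroxy-4-(7-methoxy-2,2-dimethyl-2H-chromen-6-yl)pentan-2-yl]-1-benzofuran-5-yl}ethanone (CNP0233723.1)
Conditions: Bu4NF (3 equiv), THF, 0 °C to rt; pH 7 phosphate buffer
Reagents that add atoms: none
Why: Fluoride-induced desilylation, driven by the strong Si–F bond, frees the tertiary alcohol under non-acidic conditions, so the benzylic carbinol neither dehydrates nor racemises and both stereocentres are delivered unchanged.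

## Compound list

1 | resorcinol | `Oc1cccc(O)c1` | starting material
2 | 3-methylbut-2-enoic acid | `CC(C)=CC(=O)O` | starting material
3 | 1-(2,4-dihydroxyphenyl)-3-methylbut-2-en-1-one (not isolated) | `CC(C)=CC(=O)c1ccc(O)cc1O` | intermediate
4 | 7-hydroxy-2,2-dimethylchroman-4-one | `CC1(C)CC(=O)c2ccc(O)cc2O1` | intermediate
5 | 7-methoxy-2,2-dimethylchroman-4-one | `COc1ccc2c(c1)OC(C)(C)CC2=O` | intermediate
6 | 6-bromo-7-methoxy-2,2-dimethylchroman-4-one | `COc1cc2c(cc1Br)C(=O)CC(C)(C)O2` | intermediate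
7 | (±)-6-bromo-7-methoxy-2,2-dimethylchroman-4-ol (racemic at C-4) | `COc1cc2c(cc1Br)C(O)CC(C)(C)O2` | intermediate
8 | 6-bromo-7-methoxy-2,2-dimethyl-2H-chromene | `COc1cc2c(cc1Br)C=CC(C)(C)O2` | intermediate
9 | (7-methoxy-2,2-dimethyl-2H-chromen-6-yl)lithium (not isolated) | `COc1cc2c(cc1[Li])C=CC(C)(C)O2` | intermediate
10 | lithium 1-[methoxy(methyl)amino]-1-(7-methoxy-2,2-dimethyl-2H-chromen-6-yl)ethanolate (not isolated) | `COc1cc2c(cc1C(C)([O-])N(C)OC)C=CC(C)(C)O2.[Li+]` | intermediate
11 | 1-(7-methoxy-2,2-dimethyl-2H-chromen-6-yl)ethanone | `COc1cc2c(cc1C(C)=O)C=CC(C)(C)O2` | intermediate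
12 | allylmagnesium bromide | `C=CC[Mg]Br` | starting material
13 | triisopropyl borate | `CC(C)OB(OC(C)C)OC(C)C` | starting material
14 | bromomagnesium allyltriisopropoxyborate (not isolated) | `C=CC[B-](OC(C)C)(OC(C)C)OC(C)C.[Mg+]Br` | intermediate
15 | diisopropyl allylboronate | `C=CCB(OC(C)C)OC(C)C` | intermediate
16 | diisopropyl (2S)-2-(7-methoxy-2,2-dimethyl-2H-chromen-6-yl)pent-4-en-2-yl borate (not isolated) | `COc1cc2c(cc1[C@@](C)(OB(OC(C)C)OC(C)C)CC=C)C=CC(C)(C)O2` | intermediate
17 | (2S)-2-(7-methoxy-2,2-dimethyl-2H-chromen-6-yl)pent-4-en-2-ol | `COc1cc2c(cc1[C@@](C)(O)CC=C)C=CC(C)(C)O2` | intermediate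
18 | triethyl{[(2S)-2-(7-methoxy-2,2-dimethyl-2H-chromen-6-yl)pent-4-en-2-yl]oxy}silane | `COc1cc2c(cc1[C@@](C)(O[Si](CC)(CC)CC)CC=C)C=CC(C)(C)O2` | intermediate
19 | 9-[(4S)-4-(7-methoxy-2,2-dimethyl-2H-chromen-6-yl)-4-(triethylsilyloxy)pentyl]-9-borabicyclo[3.3.1]nonane (not isolated) | `COc1cc2c(cc1[C@@](C)(O[Si](CC)(CC)CC)CCCB1C3CCCC1CCC3)C=CC(C)(C)O2` | intermediate
20 | (4S)-4-(7-methoxy-2,2-dimethyl-2H-chromen-6-yl)-4-(triethylsilyloxy)pentan-1-ol | `COc1cc2c(cc1[C@@](C)(O[Si](CC)(CC)CC)CCCO)C=CC(C)(C)O2` | intermediate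
21 | (4S)-4-(7-methoxy-2,2-dimethyl-2H-chromen-6-yl)-4-(triethylsilyloxy)pentanal (not isolated) | `COc1cc2c(cc1[C@@](C)(O[Si](CC)(CC)CC)CCC=O)C=CC(C)(C)O2` | intermediate
22 | (4S)-4-(7-methoxy-2,2-dimethyl-2H-chromen-6-yl)-4-(triethylsilyloxy)pentanoic acid | `COc1cc2c(cc1[C@@](C)(O[Si](CC)(CC)CC)CCC(=O)O)C=CC(C)(C)O2` | intermediate
23 | (4S)-4-benzyl-1,3-oxazolidin-2-one | `O=C1N[C@@H](Cc2ccccc2)CO1` | starting material
24 | (4S)-4-(7-methoxy-2,2-dimethyl-2H-chromen-6-yl)-4-(triethylsilyloxy)pentanoic pivalic anhydride (not isolated) | `COc1cc2c(cc1[C@@](C)(O[Si](CC)(CC)CC)CCC(=O)OC(=O)C(C)(C)C)C=CC(C)(C)O2` | intermediate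
25 | (4S)-4-benzyl-3-[(4S)-4-(7-methoxy-2,2-dimethyl-2H-chromen-6-yl)-4-(triethylsilyloxy)pentanoyl]-1,3-oxazolidin-2-one | `COc1cc2c(cc1[C@@](C)(O[Si](CC)(CC)CC)CCC(=O)N1[C@@H](Cc3ccccc3)COC1=O)C=CC(C)(C)O2` | intermediate
26 | sodium (Z)-enolate of 25 (not isolated) | `COc1cc2c(cc1[C@@](C)(O[Si](CC)(CC)CC)C/C=C([O-])/N1[C@@H](Cc3ccccc3)COC1=O)C=CC(C)(C)O2.[Na+]` | intermediate
27 | (4S)-4-benzyl-3-[(2S,4S)-4-(7-methoxy-2,2-dimethyl-2H-chromen-6-yl)-2-methyl-4-(triethylsilyloxy)pentanoyl]-1,3-oxazolidin-2-one | `COc1cc2c(cc1[C@@](C)(O[Si](CC)(CC)CC)C[C@H](C)C(=O)N1[C@@H](Cc3ccccc3)COC1=O)C=CC(C)(C)O2` | intermediate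
28 | (2S,4S)-4-(7-methoxy-2,2-dimethyl-2H-chromen-6-yl)-2-methyl-4-(triethylsilyloxy)pentan-1-ol | `COc1cc2c(cc1[C@@](C)(O[Si](CC)(CC)CC)C[C@H](C)CO)C=CC(C)(C)O2` | intermediate
29 | (2S,4S)-4-(7-methoxy-2,2-dimethyl-2H-chromen-6-yl)-2-methyl-4-(triethylsilyloxy)pentanal | `COc1cc2c(cc1[C@@](C)(O[Si](CC)(CC)CC)C[C@H](C)C=O)C=CC(C)(C)O2` | intermediate
30 | triethyl{[(2S,4S)-2-(7-methoxy-2,2-dimethyl-2H-chromen-6-yl)-4-methylhex-5-yn-2-yl]oxy}silane | `COc1cc2c(cc1[C@@](C)(O[Si](CC)(CC)CC)C[C@H](C)C#C)C=CC(C)(C)O2` | intermediate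
31 | 2,4-dihydroxyacetophenone | `CC(=O)c1ccc(O)cc1O` | starting material
32 | 2,4-dihydroxy-5-iodoacetophenone | `CC(=O)c1cc(I)c(O)cc1O` | intermediate
33 | 1-{2,4-dihydroxy-5-[(3S,5S)-5-(7-methoxy-2,2-dimethyl-2H-chromen-6-yl)-3-methyl-5-(triethylsilyloxy)hex-1-yn-1-yl]phenyl}ethanone (not isolated) | `COc1cc2c(cc1[C@@](C)(O[Si](CC)(CC)CC)C[C@H](C)C#Cc1cc(C(C)=O)c(O)cc1O)C=CC(C)(C)O2` | intermediate
34 | 1-{6-hydroxy-2-[(2S,4S)-4-(7-methoxy-2,2-dimethyl-2H-chromen-6-yl)-4-(triethylsilyloxy)pentan-2-yl]-1-benzofuran-5-yl}ethanone | `COc1cc2c(cc1[C@@](C)(O[Si](CC)(CC)CC)C[C@H](C)c1cc3cc(C(C)=O)c(O)cc3o1)C=CC(C)(C)O2` | intermediate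
35 | 1-{6-hydroxy-2-[(2S,4S)-4-hydroxy-4-(7-methoxy-2,2-dimethyl-2H-chromen-6-yl)pentan-2-yl]-1-benzofuran-5-yl}ethanone | `COc1cc2c(cc1[C@@](C)(O)C[C@H](C)c1cc3cc(C(C)=O)c(O)cc3o1)C=CC(C)(C)O2` | target

## Step count and risks

Total step count: 19.
Longest linear sequence: 17 steps (1–6, 8–16, 18, 19).

**Step 8.** Ketone 11 is electron-rich and ortho-substituted, so it may add slowly or with eroded ee.
- The fallback sets out from 11 and comes back at 17. It makes the carbinol carbon stereogenic first and brings in the allyl group by a stereospecific 1,2-metallate shift.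
- Transfer hydrogenation of 11 with RuCl(p-cymene)[(R,R)-TsDPEN] and HCO2Na in water/MeOH gives (1R)-1-(7-methoxy-2,2-dimethyl-2H-chromen-6-yl)ethanol F1.
- NaH and iPr2NCOCl convert this alcohol into the (1R)-N,N-diisopropylcarbamate F2.
- sBuLi in Et2O at −78 °C gives the configurationally stable lithiated carbamate F3.
- Allylboronic acid pinacol ester adds to it with retention to give the lithium boronate complex F4.
- On warming, this complex expels the carbamate with inversion at carbon and gives the (2R)-tertiary pinacol boronic ester F5.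
- NaOH/H2O2 replaces boron by OH with retention and delivers 17.

**Step 9.** The silyl triflate may ionise the very electron-rich tertiary benzylic alcohol and cause elimination to the styrene.
- The fallback drops both the protecting group and the auxiliary and ties the carbinol oxygen up in a lactone. It sets out from 17 and comes back to the route only at the target 35.
- Hydroboration–oxidation of 17 (2.3 equiv 9-BBN-H, then NaOH/H2O2) gives (4S)-4-(7-methoxy-2,2-dimethyl-2H-chromen-6-yl)pentane-1,4-diol F6.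
- nPr4N[RuO4] with N-methylmorpholine N-oxide closes the diol to the (5S)-5-aryl-5-methyl-γ-butyrolactone F7.
- LiN(iPr)2/MeI methylates the enolate anti to the aryl group, so it gives mainly the unwanted (3R,5S)-3,5-dimethyl lactone F8.
- A second deprotonation and a quench at −78 °C with bulky 2,6-di-tert-butyl-4-methylphenol put the proton on the face away from the aryl group. This gives the (3S,5S)-3,5-dimethyl lactone F9 (methyl cis to aryl), which is purified by chromatography.
- iBu2AlH in toluene at −78 °C gives the lactol F10.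
- The Ohira–Bestmann reagent with K2CO3/MeOH acts on the open hydroxy aldehyde form of the lactol to give (2S,4S)-2-(7-methoxy-2,2-dimethyl-2H-chromen-6-yl)-4-methylhex-5-yn-2-ol F11.
- Coupling of this alkynol with 32 under the conditions of step 18 gives 35 directly.

**Step 18.** The domino reaction may stall at the alkynylphenol, or the free resorcinol unit may poison the catalyst or favour alkyne homocoupling.
- The fallback separates coupling from ring closure. It sets out from 32 (with 30) and comes back at 34.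
- Ac2O/pyridine turns 32 into 4-acetyl-6-iodobenzene-1,3-diyl diacetate F12.
- The diacetate couples with 30 at room temperature (PdCl2(PPh3)2, CuI, Et3N, THF) to give the diacetoxyaryl alkyne F13.
- K2CO3 in MeOH at 50 °C then removes both acetates, and the liberated ortho phenoxide closes the furan ring to give 34.

## Further compounds

F1 | step 8 | (1R)-1-(7-methoxy-2,2-dimethyl-2H-chromen-6-yl)ethanol | `COc1cc2c(cc1[C@@H](C)O)C=CC(C)(C)O2`
F2 | step 8 | (1R)-1-(7-methoxy-2,2-dimethyl-2H-chromen-6-yl)ethyl N,N-diisopropylcarbamate | `COc1cc2c(cc1[C@@H](C)OC(=O)N(C(C)C)C(C)C)C=CC(C)(C)O2`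
F3 | step 8 | α-lithiated carbamate (lithium in place of the benzylic H, retention) | `COc1cc2c(cc1[C@@]([Li])(C)OC(=O)N(C(C)C)C(C)C)C=CC(C)(C)O2`
F4 | step 8 | lithium allyl(pinacolato)boronate complex of the carbamate (boron in place of lithium, retention) | `COc1cc2c(cc1[C@@]([B-]1(CC=C)OC(C)(C)C(C)(C)O1)(C)OC(=O)N(C(C)C)C(C)C)C=CC(C)(C)O2.[Li+]`
F5 | step 8 | 2-[(2R)-2-(7-methoxy-2,2-dimethyl-2H-chromen-6-yl)pent-4-en-2-yl]-4,4,5,5-tetramethyl-1,3,2-dioxaborolane | `COc1cc2c(cc1[C@@](C)(B1OC(C)(C)C(C)(C)O1)CC=C)C=CC(C)(C)O2`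
F6 | step 9 | (4S)-4-(7-methoxy-2,2-dimethyl-2H-chromen-6-yl)pentane-1,4-diol | `COc1cc2c(cc1[C@@](C)(O)CCCO)C=CC(C)(C)O2`
F7 | step 9 | (5S)-5-(7-methoxy-2,2-dimethyl-2H-chromen-6-yl)-5-methyldihydrofuran-2(3H)-one | `COc1cc2c(cc1[C@]1(C)CCC(=O)O1)C=CC(C)(C)O2`
F8 | step 9 | (3R,5S)-5-(7-methoxy-2,2-dimethyl-2H-chromen-6-yl)-3,5-dimethyldihydrofuran-2(3H)-one | `COc1cc2c(cc1[C@]1(C)C[C@@H](C)C(=O)O1)C=CC(C)(C)O2`
F9 | step 9 | (3S,5S)-5-(7-methoxy-2,2-dimethyl-2H-chromen-6-yl)-3,5-dimethyldihydrofuran-2(3H)-one | `COc1cc2c(cc1[C@]1(C)C[C@H](C)C(=O)O1)C=CC(C)(C)O2`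
F10 | step 9 | (3S,5S)-5-(7-methoxy-2,2-dimethyl-2H-chromen-6-yl)-3,5-dimethyltetrahydrofuran-2-ol (anomer mixture) | `COc1cc2c(cc1[C@]1(C)C[C@H](C)C(O)O1)C=CC(C)(C)O2`
F11 | step 9 | (2S,4S)-2-(7-methoxy-2,2-dimethyl-2H-chromen-6-yl)-4-methylhex-5-yn-2-ol | `COc1cc2c(cc1[C@@](C)(O)C[C@H](C)C#C)C=CC(C)(C)O2`
F12 | step 18 | 4-acetyl-6-iodobenzene-1,3-diyl diacetate | `CC(=O)Oc1cc(OC(C)=O)c(C(C)=O)cc1I`
F13 | step 18 | 4-acetyl-6-[(3S,5S)-5-(7-methoxy-2,2-dimethyl-2H-chromen-6-yl)-3-methyl-5-(triethylsilyloxy)hex-1-yn-1-yl]benzene-1,3-diyl diacetate | `COc1cc2c(cc1[C@@](C)(O[Si](CC)(CC)CC)C[C@H](C)C#Cc1cc(C(C)=O)c(OC(C)=O)cc1OC(C)=O)C=CC(C)(C)O2`
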